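**Plan**
- Retrosynthesis: remove the C2 acetate and the C6 veratrate, take the 8,9-epoxide back to a C8=C9 alkene and that to its C9=C10 isomer, then cut C5–C1 and C7–C8 of the hydroazulene together as a (4+3) disconnection. The resulting open chain is cut at the C4=C5 alkene (ynoate plus cuprate) and at C2–C3 (propargylation).
- Enabling feature: in the seven-membered ring C6 carries oxygen between C5 and C7 (a 2-oxyallyl unit), and C8–C9–C10–C1 is a diene at the alkene oxidation level. The tertiary carbinol C4 next to C5 is a latent 4,5-epoxide that ionises at C5 and keeps its oxygen on C4. C2–C3–C4 of the five-membered ring is the tether.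
- Forward: a C15 chain is built from crotonaldehyde; one cycloaddition then closes the five- and the seven-membered ring at the same time. Ketone reduction, alkene shift, epoxidation and the two esters follow.
- Stereochemistry: C2 from catalyst-controlled propargylation; C4 and C5 from a Sharpless epoxide on a geometrically defined alkene (retention at C4, inversion at C5 in the cycloaddition); C1 from the trans-fused cycloaddition transition state; C6 from equatorial hydride attack; C8 and C9 from oxygen delivery by the 6β-hydroxyl.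

Key step: step 12

Remark: bicyclic compounds are numbered as in the daucane skeleton (C1 ring-fusion carbon with methyl, C2, C3, C4 carbinol carbon with isopropyl, C5 ring-fusion CH, C6 to C10 around the seven-membered ring, methyl on C8); β is the face of the C1 methyl. The target is read as (1S,2S,4S,5R,6S,8R,9S), i.e. 2β-OAc, 4β-OH, 5α-H, 6β-ester, 8β,9β-epoxide. TBS = tert-butyldimethylsilyl, TES = triethylsilyl.

**Step 1**
Reactants: 1 (E)-but-2-enal; 2 2-(triphenylphosphoranylidene)propanal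
Product: 3 (2E,4E)-2-methylhexa-2,4-dienal
Conditions: toluene, 90 °C
Reagents that add atoms: none
Why: Wittig olefination with the stabilised formyl ylide is E-selective and should give the α-methyl enal while the (E)-crotyl double bond of 1 is kept.

**Step 2**
Reactants: 3 (2E,4E)-2-methylhexa-2,4-dienal; 4 allenylboronic acid pinacol ester
Product: 5 (4S,5E,7E)-5-methylnona-5,7-dien-1-yn-4-ol
Conditions: (S)-TRIP [(S)-3,3′-bis(2,4,6-triisopropylphenyl)-1,1′-binaphthyl-2,2′-diyl hydrogen phosphate] (5 mol %), 4 Å MS, toluene, −20 °C; aqueous work-up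
Reagents that add atoms: none
Why: Chiral phosphoric acid-catalysed propargylboration through a closed six-membered transition state (SE2′ at the allenylboronate); the (S)-acid is chosen to deliver the propargyl group to the Si face and set the future C2 as (S), the mirror image of the sense established for the (R)-acid with aryl and alkenyl aldehydes.

**Step 3**
Reactants: 5 (4S,5E,7E)-5-methylnona-5,7-dien-1-yn-4-ol
Product: 6 tert-butyl(dimethyl){[(4S,5E,7E)-5-methylnona-5,7-dien-1-yn-4-yl]oxy}silane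
Conditions: TBSCl, imidazole, DMF, rt
Reagents that add atoms: tert-butyldimethylsilyl chloride, CC(C)(C)[Si](C)(C)Cl
Why: Silylation protects the future C2 oxygen and removes the allylic alcohol that would otherwise compete in step 7.

**Step 4**
Reactants: 6 TBS ether of 5
Product: 8 methyl (5S,6E,8E)-5-{[tert-butyl(dimethyl)silyl]oxy}-6-methyldeca-6,8-dien-2-ynoate, via lithium acetylide 7 (not isolated)
Conditions: n-BuLi, THF, −78 °C; then ClCO2Me, −78 → 0 °C
Reagents that add atoms: methyl chloroformate, COC(=O)Cl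
Why: Deprotonation of the terminal alkyne and C-acylation of the acetylide give the ynoate whose ester carbon becomes C6.

**Step 5**
Reactants: 8 methyl ynoate
Product: 9 methyl (2E,5S,6E,8E)-5-{[tert-butyl(dimethyl)silyl]oxy}-6-methyl-3-(propan-2-yl)deca-2,6,8-trienoate (CH2 chain cis to the ester)
Conditions: i-PrMgCl (2 equiv), CuBr·SMe2 (1 equiv), THF, −78 °C; MeOH quench at −78 °C, then aq. NH4Cl
Reagents that add atoms: isopropylmagnesium chloride, CC(C)[Mg]Cl
Why: Syn carbocupration of the ynoate by (i-Pr)2CuMgCl at −78 °C puts isopropyl and the new vinyl hydrogen cis, so the CH2 chain ends cis to the ester, the geometry the epoxide needs.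

**Step 6**
Reactants: 9 methyl trienoate
Product: 10 (2E,5S,6E,8E)-5-{[tert-butyl(dimethyl)silyl]oxy}-6-methyl-3-(propan-2-yl)deca-2,6,8-trien-1-ol
Conditions: i-Bu2AlH (2.2 equiv), CH2Cl2, −78 → 0 °C
Reagents that add atoms: none
Why: 1,2-Reduction of the enoate with i-Bu2AlH gives the allylic alcohol needed for the epoxidation without touching the silyl ether or the diene.

**Step 7**
Reactants: 10 allylic alcohol
Product: 11 {(2S,3S)-3-[(2S,3E,5E)-2-{[tert-butyl(dimethyl)silyl]oxy}-3-methylhepta-3,5-dien-1-yl]-3-(propan-2-yl)oxiran-2-yl}methanol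
Conditions: Ti(OiPr)4 (10 mol %), L-(+)-diethyl tartrate (12 mol %), t-BuOOH, 4 Å MS, CH2Cl2, −20 °C
Reagents that add atoms: tert-butyl hydroperoxide, CC(C)(C)OO
Why: Sharpless asymmetric epoxidation with the Ti(OiPr)4/L-(+)-tartrate catalyst adds oxygen syn to the face that gives the (2S,3S)-epoxide (same facial sense as for nerol-type 3,3-disubstituted allylic alcohols), setting the future C5 and C4 with the CH2 chain cis to the carbinol carbon; the diene is not an allylic alcohol and should not react.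

**Step 8**
Reactants: 11 epoxy alcohol
Product: 12 (2R,3S)-3-[(2S,3E,5E)-2-{[tert-butyl(dimethyl)silyl]oxy}-3-methylhepta-3,5-dien-1-yl]-3-(propan-2-yl)oxirane-2-carbaldehyde
Conditions: Dess–Martin periodinane, CH2Cl2, 0 °C → rt
Reagents that add atoms: none
Why: Dess–Martin oxidation takes the primary epoxy alcohol to the aldehyde under neutral conditions that do not epimerise the epoxide carbon.

**Step 9**
Reactants: 12 epoxy aldehyde
Product: 13 1-{(2S,3S)-3-[(2S,3E,5E)-2-{[tert-butyl(dimethyl)silyl]oxy}-3-methylhepta-3,5-dien-1-yl]-3-(propan-2-yl)oxiran-2-yl}ethan-1-ol (both carbinol epimers)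
Conditions: MeMgBr, THF, −78 °C; aq. NH4Cl
Reagents that add atoms: methylmagnesium bromide, C[Mg]Br
Why: Grignard addition to the aldehyde is faster than epoxide opening at −78 °C and brings in C7; the new carbinol centre is removed in step 10.

**Step 10**
Reactants: 13 epoxy carbinol
Product: 14 1-{(2R,3S)-3-[(2S,3E,5E)-2-{[tert-butyl(dimethyl)silyl]oxy}-3-methylhepta-3,5-dien-1-yl]-3-(propan-2-yl)oxiran-2-yl}ethan-1-one
Conditions: Dess–Martin periodinane, CH2Cl2, rt
Reagents that add atoms: none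
Why: Dess–Martin oxidation of the secondary alcohol gives the α,β-epoxy methyl ketone.

**Step 11**
Reactants: 14 epoxy methyl ketone
Product: 15 triethyl[(1-{(2R,3S)-3-[(2S,3E,5E)-2-{[tert-butyl(dimethyl)silyl]oxy}-3-methylhepta-3,5-dien-1-yl]-3-(propan-2-yl)oxiran-2-yl}ethenyl)oxy]silane
Conditions: Et3SiOTf (1.2 equiv), Et3N (2 equiv), CH2Cl2, −78 → 0 °C
Reagents that add atoms: triethylsilyl trifluoromethanesulfonate, CC[Si](CC)(CC)OS(=O)(=O)C(F)(F)F
Why: Soft enolisation with silyl triflate and amine can only take place at the methyl group (the other α-carbon is the epoxide carbon), giving the epoxy enolsilane.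

**Step 12**
Reactants: 15 epoxy enolsilane
Product: 16 2β-(TBSO)-4β-(TESO)-5αH,8βH-dauc-9-en-6-one (trans ring fusion; silyl group transferred to the C4 oxygen)
Conditions: Et3SiOTf (20 mol %), CH2Cl2, −78 °C; Et3N quench
Reagents that add atoms: none
Why: Silylation of the epoxide oxygen makes C5 electrophilic with the enolsilane as neighbouring π donor (a 2-siloxyallyl cation in the limit); the C1 terminus of the (E,E)-diene attacks C5 opposite the departing C5–O bond, the enolsilane carbon C7 closes onto C8 in a concerted but asynchronous (4+3) cycloaddition, and the silyl group ends on the C4 oxygen so the acid turns over. The closest known reaction type is the silyl triflate-catalysed intramolecular (4+3) cycloaddition of epoxy enolsilanes with tethered dienes, which is known to pass the configuration of the epoxide on to the adduct. The cyclopentane closes by 5-exo attack of the C1=C10 π bond on C5 with the epoxide C4–C5 bond kept inside the new ring, and the cycloheptene closes by suprafacial union of the four-carbon diene with the three-carbon oxyallyl unit. C5 is set by inversion at the Sharpless-derived epoxide carbon and C4 keeps its configuration and its oxygen; C1 is set by the diene face presented in the extended transition state with the C4 substituent in the W position of the oxyallyl unit, which gives the trans ring fusion; C8 follows from the (E)-propenyl geometry and is erased in step 14. The step needs ionisation at C5–O and not at the tertiary C4–O, which the allylic stabilisation by the enolsilane should secure, and it needs the extended over the compact arrangement, which is expected because the epoxide geometry makes the C3 tether leave C4 on the side of the siloxy oxygen, where only the extended diene orientation lets the (E)-placed C2 reach it without strain. Capture of the allyl cation at C10 in a (3+2) sense is disfavoured because C7 and C8 are both unhindered termini.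

**Step 13**
Reactants: 16 cycloadduct ketone
Product: 17 2β-(TBSO)-4β-(TESO)-5αH,8βH-dauc-9-en-6β-ol
Conditions: LiBH(s-Bu)3, THF, −78 °C; H2O
Reagents that add atoms: none
Why: The bulky hydride LiBH(s-Bu)3 attacks the C6 ketone along the equatorial trajectory from the α face, away from the axial C1 methyl and the 4β-siloxy group, to give the axial 6β-alcohol; the C4 silyl ether blocks retro-aldol cleavage.

**Step 14**
Reactants: 17 Δ9-alcohol
Product: 18 2β-(TBSO)-4β-(TESO)-5αH-dauc-8-en-6β-ol
Conditions: RuHCl(CO)(PPh3)3 (5 mol %), toluene, 80 °C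
Reagents that add atoms: none
Why: Hydride insertion/β-hydride elimination at RuHCl(CO)(PPh3)3 through the secondary C9 alkyl moves the cis-disubstituted C9=C10 bond to the more stable trisubstituted C8=C9 position, and the walk should stop there because C1 is quaternary and further migration would need a tertiary alkyl at C8.

**Step 15**
Reactants: 18 Δ8-alcohol
Product: 19 8β,9β-epoxy-2β-(TBSO)-4β-(TESO)-5αH-daucan-6β-ol
Conditions: VO(acac)2 (5 mol %), t-BuOOH, CH2Cl2, 0 °C → rt
Reagents that add atoms: tert-butyl hydroperoxide, CC(C)(C)OO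
Why: VO(acac)2-catalysed epoxidation directed by the homoallylic 6β-hydroxyl delivers oxygen to the β face of C8=C9 (syn to the hydroxyl), setting C8 and C9 against the steric bias of the C1 methyl.

**Step 16**
Reactants: 19 epoxy alcohol; 20 3,4-dimethoxybenzoyl chloride
Product: 21 8β,9β-epoxy-2β-(TBSO)-4β-(TESO)-5αH-daucan-6β-yl 3,4-dimethoxybenzoate
Conditions: Et3N, DMAP (cat.), CH2Cl2, rt → 40 °C
Reagents that add atoms: none
Why: Acylation of the only free hydroxyl (C6) through the acylpyridinium ion; the epoxide and both silyl ethers are inert to these conditions.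

**Step 17**
Reactants: 21 bis-silyl veratrate
Product: 22 8β,9β-epoxy-2β,4β-dihydroxy-5αH-daucan-6β-yl 3,4-dimethoxybenzoate
Conditions: Bu4NF, AcOH, THF, rt → 40 °C
Reagents that add atoms: none
Why: Fluoride cleaves the tertiary TES ether and the secondary TBS ether, and the acetic acid buffer keeps the aryl ester and the epoxide intact.

**Step 18**
Reactants: 22 diol
Product: 23 2β-acetoxy-8β,9β-epoxy-4β-hydroxy-5αH-daucan-6β-yl 3,4-dimethoxybenzoate (target)
Conditions: Ac2O, pyridine, DMAP (cat.), CH2Cl2, 0 °C → rt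
Reagents that add atoms: acetic anhydride, CC(=O)OC(C)=O
Why: DMAP-catalysed acetylation takes the secondary C2 hydroxyl, while the tertiary C4 hydroxyl flanked by isopropyl and the ring fusion is too hindered to react.

**Compound list**
1 | (E)-but-2-enal (crotonaldehyde) | C/C=C/C=O | starting material
2 | 2-(triphenylphosphoranylidene)propanal | CC(C=O)=P(c1ccccc1)(c1ccccc1)c1ccccc1 | starting material
3 | (2E,4E)-2-methylhexa-2,4-dienal | O=C/C(C)=C/C=C/C | intermediate
4 | allenylboronic acid pinacol ester | C=C=CB1OC(C)(C)C(C)(C)O1 | starting material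
5 | (4S,5E,7E)-5-methylnona-5,7-dien-1-yn-4-ol | C#CC[C@H](O)/C(C)=C/C=C/C | intermediate
6 | tert-butyl(dimethyl){[(4S,5E,7E)-5-methylnona-5,7-dien-1-yn-4-yl]oxy}silane | C#CC[C@H](O[Si](C)(C)C(C)(C)C)/C(C)=C/C=C/C | intermediate
7 | lithium acetylide of 6 | [Li]C#CC[C@H](O[Si](C)(C)C(C)(C)C)/C(C)=C/C=C/C | intermediate
8 | methyl (5S,6E,8E)-5-(TBSO)-6-methyldeca-6,8-dien-2-ynoate | COC(=O)C#CC[C@H](O[Si](C)(C)C(C)(C)C)/C(C)=C/C=C/C | intermediate
9 | methyl (2E,5S,6E,8E)-5-(TBSO)-6-methyl-3-(propan-2-yl)deca-2,6,8-trienoate | COC(=O)/C=C(/C(C)C)C[C@H](O[Si](C)(C)C(C)(C)C)/C(C)=C/C=C/C | intermediate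
10 | (2E,5S,6E,8E)-5-(TBSO)-6-methyl-3-(propan-2-yl)deca-2,6,8-trien-1-ol | OC/C=C(/C(C)C)C[C@H](O[Si](C)(C)C(C)(C)C)/C(C)=C/C=C/C | intermediate
11 | {(2S,3S)-3-[(2S,3E,5E)-2-(TBSO)-3-methylhepta-3,5-dien-1-yl]-3-(propan-2-yl)oxiran-2-yl}methanol | OC[C@@H]1O[C@]1(C(C)C)C[C@H](O[Si](C)(C)C(C)(C)C)/C(C)=C/C=C/C | intermediate
12 | (2R,3S)-3-[(2S,3E,5E)-2-(TBSO)-3-methylhepta-3,5-dien-1-yl]-3-(propan-2-yl)oxirane-2-carbaldehyde | O=C[C@@H]1O[C@]1(C(C)C)C[C@H](O[Si](C)(C)C(C)(C)C)/C(C)=C/C=C/C | intermediate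
13 | 1-{(2S,3S)-3-[(2S,3E,5E)-2-(TBSO)-3-methylhepta-3,5-dien-1-yl]-3-(propan-2-yl)oxiran-2-yl}ethan-1-ol (carbinol epimers) | CC(O)[C@@H]1O[C@]1(C(C)C)C[C@H](O[Si](C)(C)C(C)(C)C)/C(C)=C/C=C/C | intermediate
14 | 1-{(2R,3S)-3-[(2S,3E,5E)-2-(TBSO)-3-methylhepta-3,5-dien-1-yl]-3-(propan-2-yl)oxiran-2-yl}ethan-1-one | CC(=O)[C@@H]1O[C@]1(C(C)C)C[C@H](O[Si](C)(C)C(C)(C)C)/C(C)=C/C=C/C | intermediate
15 | triethylsilyl enol ether of 14 (epoxy enolsilane) | C=C(O[Si](CC)(CC)CC)[C@@H]1O[C@]1(C(C)C)C[C@H](O[Si](C)(C)C(C)(C)C)/C(C)=C/C=C/C | intermediate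
16 | 2β-(TBSO)-4β-(TESO)-5αH,8βH-dauc-9-en-6-one | O=C1C[C@H](C)C=C[C@]2(C)[C@@H](O[Si](C)(C)C(C)(C)C)C[C@](O[Si](CC)(CC)CC)(C(C)C)[C@@H]12 | intermediate
17 | 2β-(TBSO)-4β-(TESO)-5αH,8βH-dauc-9-en-6β-ol | O[C@H]1C[C@H](C)C=C[C@]2(C)[C@@H](O[Si](C)(C)C(C)(C)C)C[C@](O[Si](CC)(CC)CC)(C(C)C)[C@@H]12 | intermediate
18 | 2β-(TBSO)-4β-(TESO)-5αH-dauc-8-en-6β-ol | O[C@H]1CC(C)=CC[C@]2(C)[C@@H](O[Si](C)(C)C(C)(C)C)C[C@](O[Si](CC)(CC)CC)(C(C)C)[C@@H]12 | intermediate
19 | 8β,9β-epoxy-2β-(TBSO)-4β-(TESO)-5αH-daucan-6β-ol | O[C@H]1C[C@@]3(C)O[C@H]3C[C@]2(C)[C@@H](O[Si](C)(C)C(C)(C)C)C[C@](O[Si](CC)(CC)CC)(C(C)C)[C@@H]12 | intermediate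
20 | 3,4-dimethoxybenzoyl chloride | COc1ccc(C(Cl)=O)cc1OC | starting material
21 | 8β,9β-epoxy-2β-(TBSO)-4β-(TESO)-5αH-daucan-6β-yl 3,4-dimethoxybenzoate | COc1ccc(C(=O)O[C@H]2C[C@@]3(C)O[C@H]3C[C@]3(C)[C@@H](O[Si](C)(C)C(C)(C)C)C[C@](O[Si](CC)(CC)CC)(C(C)C)[C@@H]23)cc1OC | intermediate
22 | 8β,9β-epoxy-2β,4β-dihydroxy-5αH-daucan-6β-yl 3,4-dimethoxybenzoate | COc1ccc(C(=O)O[C@H]2C[C@@]3(C)O[C@H]3C[C@]3(C)[C@@H](O)C[C@](O)(C(C)C)[C@@H]23)cc1OC | intermediate
23 | 2β-acetoxy-8β,9β-epoxy-4β-hydroxy-5αH-daucan-6β-yl 3,4-dimethoxybenzoate | COc1ccc(C(=O)O[C@H]2C[C@@]3(C)O[C@H]3C[C@]3(C)[C@@H](OC(C)=O)C[C@](O)(C(C)C)[C@@H]23)cc1OC | target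

**Totals**
Total step count: 18. Longest linear sequence: 18 steps (1 to 23).

**Steps most likely to fail**

Step 12. The attacking diene terminus C1 carries an inside methyl group, so the s-cis geometry needed for seven-ring closure is strained. The likely failures are capture of the allyl cation at C10, elimination, loss of control over the ring fusion, or ionisation at the tertiary C4–O bond with a 1,2-shift.

Fallback (sets out from 6, comes back at 16): the same two bonds are made by carbenoid cyclopropanation followed by a divinylcyclopropane rearrangement.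
- The lithium acetylide 7 is acylated with N-methoxy-N-methylacetamide to the ynone (6S,7E,9E)-6-(TBSO)-7-methylundeca-7,9-dien-3-yn-2-one F1.
- Conjugate addition of pyrrolidine gives the enaminone (3E,6S,7E,9E)-6-(TBSO)-7-methyl-4-(pyrrolidin-1-yl)undeca-3,7,9-trien-2-one F2, and aqueous AcOH hydrolyses it to the 1,3-diketone (6S,7E,9E)-6-(TBSO)-7-methylundeca-7,9-diene-2,4-dione F3.
- Diazo transfer (4-acetamidobenzenesulfonyl azide, Et3N) gives the 3-diazo-2,4-dione F4, and Et3SiOTf/Et3N turns its acetyl group into a 2-siloxyvinyl group, giving (6S,7E,9E)-3-diazo-6-(TBSO)-7-methyl-2-(TESO)undeca-1,7,9-trien-4-one F5.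
- Rh2(OAc)4 in CH2Cl2 should then cyclopropanate the C1=C10 alkene to the cis-divinylcyclopropane 4-(TBSO)-5-methyl-6-[(E)-prop-1-enyl]-1-[1-(TESO)ethenyl]bicyclo[3.1.0]hexan-2-one F6 (not isolated), with the C2 silyl ether exo and therefore cis to the C1 methyl.
- On warming in toluene F6 should undergo Cope rearrangement to the hydroazulene 2β-(TBSO)-6-(TESO)-1,8-dimethylbicyclo[5.3.0]deca-5,9-dien-4-one F7; C5–C1 comes from the cyclopropanation and C7–C8 from the sigmatropic shift.
- i-PrMgCl/CeCl3 should add to the C4 ketone anti to the C1 methyl and the C2 siloxy group, and capping in the same flask with Et3SiOTf gives the 4β,6-bis(TESO) dienol ether F8.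
- K2CO3 in MeOH cleaves only the enol silyl ether, with protonation of C5 expected anti to the C1 methyl and the C4 siloxy group, to give 16.

Step 14. The metal hydride may fail to insert into the hindered cis-disubstituted alkene next to the quaternary C1, or the free alcohol may be dehydrogenated.

Fallback (sets out from 16, comes back at 18): the alkene is moved through the ketone.
- IBX (DMSO, 70 °C) dehydrogenates C7–C8, the only α,β position with a β-hydrogen, to the dienone 2β-(TBSO)-4β-(TESO)-5αH-dauca-7,9-dien-6-one F9.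
- Li/NH3 (THF, −78 °C) with NH4Cl quench reduces the dienone at its terminus and protonates the dienolate kinetically at C7, giving the β,γ-enone 2β-(TBSO)-4β-(TESO)-5αH-dauc-8-en-6-one F10.
- Immediate reduction of F10 with LiBH(s-Bu)3 at −78 °C gives 18.

Step 15. Oxygen delivery to the congested β face may be slow, so that undirected α-face epoxidation or oxidation of the alcohol competes.

Fallback (sets out from 18, comes back at 21): the β-epoxide is made by a halohydrin route.
- 18 is first acylated with 20 (Et3N, DMAP) to 2β-(TBSO)-4β-(TESO)-5αH-dauc-8-en-6β-yl 3,4-dimethoxybenzoate F11.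
- NBS in aqueous THF forms the bromonium ion on the open α face and water opens it at the tertiary C8 from the β face, giving the bromohydrin 9α-bromo-8β-hydroxy-2β-(TBSO)-4β-(TESO)-5αH-daucan-6β-yl 3,4-dimethoxybenzoate F12.
- DBU closes the 8β,9β-epoxide by displacement of bromide with inversion at C9, giving 21.

**Further compounds**
F1 | step 12 | (6S,7E,9E)-6-(TBSO)-7-methylundeca-7,9-dien-3-yn-2-one | CC(=O)C#CC[C@H](O[Si](C)(C)C(C)(C)C)/C(C)=C/C=C/C
F2 | step 12 | (3E,6S,7E,9E)-6-(TBSO)-7-methyl-4-(pyrrolidin-1-yl)undeca-3,7,9-trien-2-one | CC(=O)/C=C(\C[C@H](O[Si](C)(C)C(C)(C)C)/C(C)=C/C=C/C)N1CCCC1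
F3 | step 12 | (6S,7E,9E)-6-(TBSO)-7-methylundeca-7,9-diene-2,4-dione | CC(=O)CC(=O)C[C@H](O[Si](C)(C)C(C)(C)C)/C(C)=C/C=C/C
F4 | step 12 | (6S,7E,9E)-3-diazo-6-(TBSO)-7-methylundeca-7,9-diene-2,4-dione | CC(=O)C(=[N+]=[N-])C(=O)C[C@H](O[Si](C)(C)C(C)(C)C)/C(C)=C/C=C/C
F5 | step 12 | (6S,7E,9E)-3-diazo-6-(TBSO)-7-methyl-2-(TESO)undeca-1,7,9-trien-4-one | C=C(O[Si](CC)(CC)CC)C(=[N+]=[N-])C(=O)C[C@H](O[Si](C)(C)C(C)(C)C)/C(C)=C/C=C/C
F6 | step 12 | 4-(TBSO)-5-methyl-6-[(E)-prop-1-enyl]-1-[1-(TESO)ethenyl]bicyclo[3.1.0]hexan-2-one (cis-divinylcyclopropane) | C=C(O[Si](CC)(CC)CC)[C@]12C(=O)C[C@H](O[Si](C)(C)C(C)(C)C)[C@@]1(C)[C@@H]2/C=C/C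
F7 | step 12 | 2β-(TBSO)-6-(TESO)-1,8-dimethylbicyclo[5.3.0]deca-5,9-dien-4-one | CC[Si](CC)(CC)OC1=C2C(=O)C[C@H](O[Si](C)(C)C(C)(C)C)[C@@]2(C)C=C[C@@H](C)C1
F8 | step 12 | 2β-(TBSO)-4β,6-bis(TESO)-8βH-dauca-5,9-diene | CC[Si](CC)(CC)OC1=C2[C@@](O[Si](CC)(CC)CC)(C(C)C)C[C@H](O[Si](C)(C)C(C)(C)C)[C@@]2(C)C=C[C@@H](C)C1
F9 | step 14 | 2β-(TBSO)-4β-(TESO)-5αH-dauca-7,9-dien-6-one | O=C1C=C(C)C=C[C@]2(C)[C@@H](O[Si](C)(C)C(C)(C)C)C[C@](O[Si](CC)(CC)CC)(C(C)C)[C@@H]12
F10 | step 14 | 2β-(TBSO)-4β-(TESO)-5αH-dauc-8-en-6-one | O=C1CC(C)=CC[C@]2(C)[C@@H](O[Si](C)(C)C(C)(C)C)C[C@](O[Si](CC)(CC)CC)(C(C)C)[C@@H]12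
F11 | step 15 | 2β-(TBSO)-4β-(TESO)-5αH-dauc-8-en-6β-yl 3,4-dimethoxybenzoate | COc1ccc(C(=O)O[C@H]2CC(C)=CC[C@]3(C)[C@@H](O[Si](C)(C)C(C)(C)C)C[C@](O[Si](CC)(CC)CC)(C(C)C)[C@@H]23)cc1OC
F12 | step 15 | 9α-bromo-8β-hydroxy-2β-(TBSO)-4β-(TESO)-5αH-daucan-6β-yl 3,4-dimethoxybenzoate | COc1ccc(C(=O)O[C@H]2C[C@@](C)(O)[C@H](Br)C[C@]3(C)[C@@H](O[Si](C)(C)C(C)(C)C)C[C@](O[Si](CC)(CC)CC)(C(C)C)[C@@H]23)cc1OC
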